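Ring A is C1 (benzoyl), C2 (C=O), C3, C4 (C=O), C5 (geranyl), C9 (C=O); the bridges are C5–C6–C7–C8(Me2)–C1 and C7–C10–C11–C3; the cyclopentane is C3–C11–C12(Me2)–C13–C14; side-chain atoms carry primes.
Enabling feature: the cage bonds C7–C10 and C8–C1 both leave the C6–C7=C8 unit of a prenyl group on C5, so the seven-membered ring C3–C4–C5–C6–C7–C10–C11 and the six-membered ring C1–C8–C7–C6–C5–C9 can close in one cationic event between a C10 aldehyde, that alkene and the enol carbon C1.
Retrosynthesis: cut C5'–C6' and C4'=C5' of the geranyl tail (back to prenyl), put oxygen back on C10, cut C7–C10 and C8–C1 to a spiro gem-diprenyl trione aldehyde; then cut both C5–prenyl bonds, C1–C2 and C4–C5 to benzoylacetone and a cis-fused lactone acid; then cut C3–C14 and C3–C11 to a bromomalonate and 5-bromo-3,3-dimethylpentanal.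
Forward: γ-lactone, cyclopentane, ring A (two Claisen acylations), then both cage rings in the key step; deoxygenation at C10 and extension of the spectator prenyl group follow.
Stereochemistry: C11 comes from an enantioselective organocatalytic α-alkylation; C3 follows from the forced cis fusion of the bicyclic lactone, whose lactone carbonyl becomes C2 and whose acid carbonyl becomes C4; C5, C7 and C1 are fixed by the cage closure; the E alkene comes from Riley oxidation of the (E)-methyl group.

Key step: step 10

Assumption: the enamine of the neopentyl-type bromo aldehyde is attacked on its Si face, as unbranched aldehydes are with the (2R,5S)-imidazolidinone; should the sense be reversed, the (2S,5R)-catalyst would be used.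
Remark: enolised triones are written as one tautomer, and the CIP descriptor of the spiro carbon refers to that tautomer.

Step 1
Reactants: 1 methyl 3,3-dimethylpent-4-enoate
Product: 2 methyl 5-bromo-3,3-dimethylpentanoate
Conditions: HBr (g), (PhCO2)2 (cat.), hexane, hν, 0 °C
Reagents that add atoms: hydrogen bromide, Br
Why: Radical-chain (peroxide-effect) anti-Markovnikov hydrobromination of a monosubstituted alkene puts bromine on the terminal carbon (future C14), the secondary radical beside the quaternary carbon has no rearrangement path, and the ester is inert.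

Step 2
Reactants: 2 methyl 5-bromo-3,3-dimethylpentanoate
Product: 3 5-bromo-3,3-dimethylpentanal
Conditions: i-Bu2AlH (1.05 equiv), CH2Cl2, −78 °C; MeOH, then aq. potassium sodium tartrate
Reagents that add atoms: none
Why: Partial ester reduction with i-Bu2AlH should stop at the aldehyde because the aluminium hemiacetal persists at −78 °C, and a primary alkyl bromide is not reduced.

Step 3
Reactants: 3 5-bromo-3,3-dimethylpentanal (2 equiv); 4 diethyl bromomalonate
Product: 7 ethyl (4S)-4-(4-bromo-2-methylbutan-2-yl)-2-oxooxolane-3-carboxylate (both C3 epimers), via α-malonyl aldehyde 5 (not isolated), via hydroxy diester 6 (not isolated)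
Conditions: (2R,5S)-2-tert-butyl-3,5-dimethylimidazolidin-4-one·CF3SO3H (20 mol%), Ru(bpy)3Cl2 (0.5 mol%), 2,6-lutidine, DMF, visible light, 23 °C; then MeOH, NaBH4, 0 °C; then TsOH·H2O (cat.), CH2Cl2, 23 °C
Reagents that add atoms: diethyl bromomalonate (4), CCOC(=O)C(Br)C(=O)OCC
Why: Enantioselective photoredox organocatalytic α-alkylation of an aldehyde, in which the malonyl radical adds to the Si face of the E-enamine (the face away from the 5-methyl group) and so sets C11, followed by immediate borohydride reduction that protects this α-stereocentre from enolisation and lets the γ-hydroxy malonate lactonise.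

Step 4
Reactants: 7 ethyl (4S)-4-(4-bromo-2-methylbutan-2-yl)-2-oxooxolane-3-carboxylate
Product: 8 ethyl (3aR,6aS)-4,4-dimethyl-1-oxohexahydro-1H-cyclopenta[c]furan-6a-carboxylate
Conditions: Cs2CO3 (1.5 equiv), MeCN, 50 °C
Reagents that add atoms: none
Why: Intramolecular 5-exo-tet C-alkylation of the α-carboxy lactone enolate by the primary bromide closes the cyclopentane, and the three-atom tether from C11 reaches only the enolate face that gives the cis-fused bicyclo[3.3.0] system, so C3 is set by C11 with the lactone carbonyl cis and the ester trans to C10.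

Step 5
Reactants: 8 ethyl (3aR,6aS)-4,4-dimethyl-1-oxohexahydro-1H-cyclopenta[c]furan-6a-carboxylate
Product: 10 (3aR,6aS)-4,4-dimethyl-1-oxohexahydro-1H-cyclopenta[c]furan-6a-carboxylic acid, via dilithium hydroxy dicarboxylate 9 (not isolated)
Conditions: LiOH (4 equiv), THF/H2O, 40 °C; then 2 M HCl, 0 °C
Reagents that add atoms: lithium hydroxide, [Li+].[OH-]
Why: Saponification opens the lactone and cleaves the ethyl ester, and on acidification only the carboxyl group cis to the hydroxymethyl arm can relactonise (a trans-fused bicyclo[3.3.0] lactone is out of reach), so a single lactone acid should result in which the two carbonyl groups on C3 are chemically different.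

Step 6
Reactants: 10 (3aR,6aS)-4,4-dimethyl-1-oxohexahydro-1H-cyclopenta[c]furan-6a-carboxylic acid; 11 1-phenylbutane-1,3-dione (benzoylacetone)
Product: 13 1-[(3aR,6aS)-4,4-dimethyl-1-oxohexahydro-1H-cyclopenta[c]furan-6a-yl]-5-phenylpentane-1,3,5-trione, via acid chloride 12 (not isolated)
Conditions: (COCl)2, DMF (cat.), CH2Cl2, 0 → 23 °C, evaporate; 11 (2.5 equiv), LiN(i-Pr)2 (5 equiv), THF, −78 → 0 °C, then 12 added at −78 °C; AcOH
Reagents that add atoms: 1-phenylbutane-1,3-dione (11), CC(=O)CC(=O)c1ccccc1
Why: Claisen-type acylation of a β-diketone 1,3-dianion at its terminal carbon forms C4–C5, the acid chloride being far more electrophilic than the hindered lactone so that the acid carbonyl becomes C4 and the lactone carbonyl is kept for C2, and inverse addition to excess dianion limits double acylation.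

Step 7
Reactants: 13 1-[(3aR,6aS)-4,4-dimethyl-1-oxohexahydro-1H-cyclopenta[c]furan-6a-yl]-5-phenylpentane-1,3,5-trione
Product: 14 (1R,5S)-7-benzoyl-8-hydroxy-1-(hydroxymethyl)-2,2-dimethylspiro[4.5]dec-7-ene-6,10-dione
Conditions: KN(SiMe3)2 (3 equiv), THF, −78 → 23 °C; 1 M HCl, 0 °C
Reagents that add atoms: none
Why: Intramolecular Claisen (Dieckmann-type) acylation in which the carbon between the benzoyl and C9 carbonyls (C1) attacks the lactone carbonyl C2 in the only feasible ring size (six), the lactone opening to free the C10 alcohol and the acidic 2-acyl-1,3,5-trione anion providing the driving force, while no bond at C3 or C11 is touched.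

Step 8
Reactants: 14 (1R,5S)-7-benzoyl-8-hydroxy-1-(hydroxymethyl)-2,2-dimethylspiro[4.5]dec-7-ene-6,10-dione; 15 prenyl bromide (1-bromo-3-methylbut-2-ene)
Product: 17 (1R,5S)-7-benzoyl-8-hydroxy-1-(hydroxymethyl)-2,2-dimethyl-9,9-bis(3-methylbut-2-en-1-yl)spiro[4.5]dec-7-ene-6,10-dione, via monoprenyl trione 16 (not isolated)
Conditions: NaOMe (3.3 equiv), 15 (2.6 equiv), MeOH, 0 → 23 °C
Reagents that add atoms: prenyl bromide (15), CC(C)=CCBr
Why: Base-mediated double C-alkylation of an acylphloroglucinol-type trione (dearomative gem-prenylation as in the lupulone series) should occur at C5, the only ring carbon without the acyl group, with the protic solvent favouring C- over O-alkylation, and two identical groups on C5 create no stereocentre.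

Step 9
Reactants: 17 (1R,5S)-7-benzoyl-8-hydroxy-1-(hydroxymethyl)-2,2-dimethyl-9,9-bis(3-methylbut-2-en-1-yl)spiro[4.5]dec-7-ene-6,10-dione
Product: 18 (1R,5S)-7-benzoyl-8-hydroxy-2,2-dimethyl-9,9-bis(3-methylbut-2-en-1-yl)-6,10-dioxospiro[4.5]dec-7-ene-1-carbaldehyde
Conditions: SO3·pyridine (3 equiv), Me2SO, i-Pr2NEt, CH2Cl2, 0 °C
Reagents that add atoms: none
Why: Parikh–Doering oxidation of the primary alcohol is chosen because it is non-radical and free of hypervalent-iodine or metal oxidants that could oxidise the enol or start oxidative cyclisation onto the prenyl groups, and C11, flanked by two quaternary carbons, should not epimerise under the amine base.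

Step 10
Reactants: 18 (1R,5S)-7-benzoyl-8-hydroxy-2,2-dimethyl-9,9-bis(3-methylbut-2-en-1-yl)-6,10-dioxospiro[4.5]dec-7-ene-1-carbaldehyde
Product: 19 (1S,3S,5R,7R,10R,11R)-1-benzoyl-10-hydroxy-8,8,12,12-tetramethyl-5-(3-methylbut-2-en-1-yl) cage trione (C2, C4, C9 ketones; homoadamantane C1–C11 with cyclopentane C3/C11–C14 fused on C3–C11; hydroxyl on the C6 side of C10)
Conditions: Me2AlCl (3 equiv), CH2Cl2, −78 → 0 °C; 1 M HCl
Reagents that add atoms: none
Why: One equivalent of Me2AlCl turns the acidic enol into an aluminium triketonate (methane is lost) and further Lewis acid activates the C10 aldehyde, whereupon the prenyl group on the C11 face of C5 adds through C7 (Prins addition, bond C7–C10) and the tertiary C8 cation is captured by C1 of the triketonate (bond C8–C1). The closest known reaction types are the Lewis-acid Prins cyclisation ended by capture of the cation with a carbon nucleophile and the cation–enol closure of the bicyclo[3.3.1]nonane in dearomatised prenylated acylphloroglucinols. The seven-membered ring C3–C4–C5–C6–C7–C10–C11 closes 7-exo at the carbonyl carbon with oxygen and C8 left outside the ring, and the six-membered ring C1–C8–C7–C6–C5–C9 closes by capture of the exocyclic cation at the central carbon of the triketonate. C5 is set by desymmetrisation, since only the prenyl group on the ring A face that carries the C11 arm can reach C10; C7 and C1 are dictated by the cage, all three bridges lying on one face of ring A; C10 is expected from an antiperiplanar approach with oxygen turned away from C8 and is removed later. The step needs Prins addition to win over aldol addition of C1 to the aldehyde and over proton loss or O-capture at C8: the aldol adduct of a triketonate is reversible, no protic acid is present so the second prenyl group stays a spectator, and C7, once tied under ring A by two bridges, aims C8 at the π-face of C1 while the enol oxygens lie in the ring plane.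

Step 11
Reactants: 19 C10-hydroxy prenyl cage trione
Product: 21 O-(cage C10) S-methyl dithiocarbonate (xanthate of 19), via sodium xanthate 20 (not isolated)
Conditions: NaH (1.5 equiv), imidazole (cat.), THF, 0 °C; CS2; then MeI, 23 °C
Reagents that add atoms: carbon disulfide, S=C=S; iodomethane, CI
Why: Xanthate formation (first half of the Barton–McCombie deoxygenation) uses the smallest electrophile for a hindered secondary alkoxide, the molecule has no enolisable position, and the cage keeps the alkoxide from reaching C2 or C4 through a five-membered transition state, so retro-Claisen opening is not expected.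

Step 12
Reactants: 21 xanthate of 19
Product: 22 (1S,3S,5R,7R,11R)-1-benzoyl-8,8,12,12-tetramethyl-5-(3-methylbut-2-en-1-yl) cage trione (C10 now CH2)
Conditions: Bu3SnH (3 equiv, 0.2 M), AIBN (cat.), toluene, 90 °C
Reagents that add atoms: none
Why: Barton–McCombie radical deoxygenation, in which the concentrated stannane should reduce the secondary C10 radical faster than it can add to the remote prenyl alkene or fragment, and no stereocentre is affected.

Step 13
Reactants: 22 deoxygenated prenyl cage trione
Product: 24 (E)-enal, the cage trione carrying (2E)-3-methyl-4-oxobut-2-en-1-yl on C5, via allylic alcohol 23 (not isolated)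
Conditions: SeO2 (2.2 equiv), 1,4-dioxane, H2O (trace), 90 °C
Reagents that add atoms: selenium dioxide, O=[Se]=O
Why: Riley allylic oxidation (ene reaction then [2,3]-sigmatropic shift) of the single remaining trisubstituted alkene attacks the methyl group trans to the chain at the more substituted alkene end and so gives the (E)-enal, while all ketones are non-enolisable and the C1' methylene at the less substituted end is left alone.

Step 14
Reactants: 24 (E)-enal
Product: 25 (E)-diene, the cage trione carrying (2E)-3-methylpenta-2,4-dien-1-yl on C5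
Conditions: Ph3PCH3Br (1.5 equiv), KN(SiMe3)2 (1.4 equiv), THF, 0 °C; then 24, −78 → 0 °C
Reagents that add atoms: methyltriphenylphosphonium bromide, C[P+](c1ccccc1)(c1ccccc1)c1ccccc1.[Br-]
Why: Wittig methylenation should be selective for the aldehyde over the four ketones, each of which sits between fully substituted carbons, and it leaves the E geometry of the trisubstituted alkene untouched.

Step 15
Reactants: 25 (E)-diene; 26 1-bromo-2-methylprop-1-ene
Product: 28 CNP0168637.1, the (1S,3S,5R,7R,11R)-1-benzoyl-5-[(2E)-3,7-dimethylocta-2,6-dien-1-yl]-8,8,12,12-tetramethyl cage trione, via B-alkyl-9-BBN 27 (not isolated)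
Conditions: 9-borabicyclo[3.3.1]nonane (9-BBN-H, 1.2 equiv), THF, 0 → 23 °C; then 26 (3 equiv), Pd(dppf)Cl2 (10 mol%), AsPh3, aq. K3PO4, DMF, 23 °C
Reagents that add atoms: 1-bromo-2-methylprop-1-ene (26), CC(C)=CBr
Why: Chemo- and regioselective hydroboration of the monosubstituted end of the diene (boron on terminal C5') followed by B-alkyl Suzuki–Miyaura coupling with the vinyl bromide forms C5'–C6' and completes the geranyl chain without touching the E alkene or the hindered ketones.

Compound list
1 | methyl 3,3-dimethylpent-4-enoate | COC(=O)CC(C)(C)C=C | starting material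
2 | methyl 5-bromo-3,3-dimethylpentanoate | COC(=O)CC(C)(C)CCBr | intermediate
3 | 5-bromo-3,3-dimethylpentanal | O=CCC(C)(C)CCBr | intermediate
4 | diethyl bromomalonate (diethyl 2-bromopropanedioate) | CCOC(=O)C(Br)C(=O)OCC | starting material
5 | diethyl 2-[(2S)-5-bromo-3,3-dimethyl-1-oxopentan-2-yl]propanedioate (not isolated) | CCOC(=O)C(C(=O)OCC)[C@H](C=O)C(C)(C)CCBr | intermediate
6 | diethyl 2-[(2S)-5-bromo-1-hydroxy-3,3-dimethylpentan-2-yl]propanedioate (not isolated) | CCOC(=O)C(C(=O)OCC)[C@H](CO)C(C)(C)CCBr | intermediate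
7 | ethyl (4S)-4-(4-bromo-2-methylbutan-2-yl)-2-oxooxolane-3-carboxylate, both C3 epimers | CCOC(=O)C1C(=O)OC[C@@H]1C(C)(C)CCBr | intermediate
8 | ethyl (3aR,6aS)-4,4-dimethyl-1-oxohexahydro-1H-cyclopenta[c]furan-6a-carboxylate (cis-fused) | CCOC(=O)[C@]12CCC(C)(C)[C@H]1COC2=O | intermediate
9 | dilithium (2R)-2-(hydroxymethyl)-3,3-dimethylcyclopentane-1,1-dicarboxylate (not isolated) | [Li+].[Li+].[O-]C(=O)C1(C([O-])=O)CCC(C)(C)[C@H]1CO | intermediate
10 | (3aR,6aS)-4,4-dimethyl-1-oxohexahydro-1H-cyclopenta[c]furan-6a-carboxylic acid | OC(=O)[C@]12CCC(C)(C)[C@H]1COC2=O | intermediate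
11 | 1-phenylbutane-1,3-dione (benzoylacetone) | CC(=O)CC(=O)c1ccccc1 | starting material
12 | (3aR,6aR)-4,4-dimethyl-1-oxohexahydro-1H-cyclopenta[c]furan-6a-carbonyl chloride (not isolated) | ClC(=O)[C@]12CCC(C)(C)[C@H]1COC2=O | intermediate
13 | 1-[(3aR,6aS)-4,4-dimethyl-1-oxohexahydro-1H-cyclopenta[c]furan-6a-yl]-5-phenylpentane-1,3,5-trione | O=C(CC(=O)CC(=O)c1ccccc1)[C@]12CCC(C)(C)[C@H]1COC2=O | intermediate
14 | (1R,5S)-7-benzoyl-8-hydroxy-1-(hydroxymethyl)-2,2-dimethylspiro[4.5]dec-7-ene-6,10-dione | OC[C@@H]1C(C)(C)CC[C@]12C(=O)C(C(=O)c3ccccc3)=C(O)CC2=O | intermediate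
15 | prenyl bromide (1-bromo-3-methylbut-2-ene) | CC(C)=CCBr | starting material
16 | 7-benzoyl-8-hydroxy-1-(hydroxymethyl)-2,2-dimethyl-9-(3-methylbut-2-en-1-yl)spiro[4.5]dec-7-ene-6,10-dione, (1R,5S), both C9 epimers (not isolated) | OC[C@@H]1C(C)(C)CC[C@]12C(=O)C(C(=O)c3ccccc3)=C(O)C(CC=C(C)C)C2=O | intermediate
17 | (1R,5S)-7-benzoyl-8-hydroxy-1-(hydroxymethyl)-2,2-dimethyl-9,9-bis(3-methylbut-2-en-1-yl)spiro[4.5]dec-7-ene-6,10-dione | OC[C@@H]1C(C)(C)CC[C@]12C(=O)C(C(=O)c3ccccc3)=C(O)C(CC=C(C)C)(CC=C(C)C)C2=O | intermediate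
18 | (1R,5S)-7-benzoyl-8-hydroxy-2,2-dimethyl-9,9-bis(3-methylbut-2-en-1-yl)-6,10-dioxospiro[4.5]dec-7-ene-1-carbaldehyde (key-step precursor) | O=C[C@@H]1C(C)(C)CC[C@]12C(=O)C(C(=O)c3ccccc3)=C(O)C(CC=C(C)C)(CC=C(C)C)C2=O | intermediate
19 | (1S,3S,5R,7R,10R,11R)-1-benzoyl-10-hydroxy-8,8,12,12-tetramethyl-5-(3-methylbut-2-en-1-yl) cage-2,4,9-trione (key-step product; skeleton numbering of the plan) | CC(C)=CC[C@@]12C[C@H]3[C@@H](O)[C@@H]4C(C)(C)CC[C@]4(C1=O)C(=O)[C@@](C(=O)c1ccccc1)(C2=O)C3(C)C | intermediate
20 | sodium O-(cage C10) dithiocarbonate of 19 (not isolated) | [Na+].CC(C)=CC[C@@]12C[C@H]3[C@@H](OC(=S)[S-])[C@@H]4C(C)(C)CC[C@]4(C1=O)C(=O)[C@@](C(=O)c1ccccc1)(C2=O)C3(C)C | intermediate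
21 | O-(cage C10) S-methyl dithiocarbonate of 19 | CC(C)=CC[C@@]12C[C@H]3[C@@H](OC(=S)SC)[C@@H]4C(C)(C)CC[C@]4(C1=O)C(=O)[C@@](C(=O)c1ccccc1)(C2=O)C3(C)C | intermediate
22 | (1S,3S,5R,7R,11R)-1-benzoyl-8,8,12,12-tetramethyl-5-(3-methylbut-2-en-1-yl) cage-2,4,9-trione | CC(C)=CC[C@@]12C[C@H]3C[C@@H]4C(C)(C)CC[C@]4(C1=O)C(=O)[C@@](C(=O)c1ccccc1)(C2=O)C3(C)C | intermediate
23 | cage trione of 22 with (2E)-4-hydroxy-3-methylbut-2-en-1-yl on C5 (not isolated) | OC/C(C)=C/C[C@@]12C[C@H]3C[C@@H]4C(C)(C)CC[C@]4(C1=O)C(=O)[C@@](C(=O)c1ccccc1)(C2=O)C3(C)C | intermediate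
24 | cage trione of 22 with (2E)-3-methyl-4-oxobut-2-en-1-yl on C5 | O=C/C(C)=C/C[C@@]12C[C@H]3C[C@@H]4C(C)(C)CC[C@]4(C1=O)C(=O)[C@@](C(=O)c1ccccc1)(C2=O)C3(C)C | intermediate
25 | cage trione of 22 with (2E)-3-methylpenta-2,4-dien-1-yl on C5 | C=C/C(C)=C/C[C@@]12C[C@H]3C[C@@H]4C(C)(C)CC[C@]4(C1=O)C(=O)[C@@](C(=O)c1ccccc1)(C2=O)C3(C)C | intermediate
26 | 1-bromo-2-methylprop-1-ene | CC(C)=CBr | starting material
27 | cage trione of 22 with (2E)-5-(9-borabicyclo[3.3.1]nonan-9-yl)-3-methylpent-2-en-1-yl on C5 (not isolated) | C1CCC2CCCC1B2CC/C(C)=C/C[C@@]12C[C@H]3C[C@@H]4C(C)(C)CC[C@]4(C1=O)C(=O)[C@@](C(=O)c1ccccc1)(C2=O)C3(C)C | intermediate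
28 | CNP0168637.1, (1S,3S,5R,7R,11R)-1-benzoyl-5-[(2E)-3,7-dimethylocta-2,6-dien-1-yl]-8,8,12,12-tetramethyl cage-2,4,9-trione | CC(C)=CCC/C(C)=C/C[C@@]12C[C@H]3C[C@@H]4C(C)(C)CC[C@]4(C1=O)C(=O)[C@@](C(=O)c1ccccc1)(C2=O)C3(C)C | target

Total step count: 15
Longest linear sequence: 15 steps (1 to 28)

Steps most likely to fail

Step 10. The cascade may stall after the Prins addition: the C8 cation can lose a proton (carbonyl-ene outcome) or be held as the tertiary chloride, and the aldehyde can be parked in a reversible aldol at C1, so that the second ring does not close. The fallback sets out from 18 and returns at 19. Aldehyde 18 would be treated with Me2AlCl (3 equiv) in CH2Cl2 at −78 °C and quenched cold, so that chloride capture ends the Prins addition at the C8-chloro C10-hydroxy bicyclic enol F1. AgOTf with 2,6-di-tert-butylpyridine in CH2Cl2 at −40 °C would then ionise only the tertiary chloride, leaving the spectator prenyl group alone, and C1 would close the six-membered ring to give 19.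

Step 3. Radical capture by the enamine of a neopentyl-type aldehyde may be slow, so that reduction of the bromomalonate outruns C–C bond formation, and the α-stereocentre may erode by enolisation before the borohydride is added. The fallback sets out from 1 and returns at 10.
- Ester 1 would be reduced with LiAlH4 to 3,3-dimethylpent-4-en-1-ol F2 and converted with I2, PPh3 and imidazole into 5-iodo-3,3-dimethylpent-1-ene F3.
- F3 would alkylate sodium diethyl malonate to give diethyl 2-(3,3-dimethylpent-4-en-1-yl)propanedioate F4, and iodination (NaH, N-iodosuccinimide) would give diethyl 2-iodo-2-(3,3-dimethylpent-4-en-1-yl)propanedioate F5.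
- Iodine-atom-transfer 5-exo cyclisation ((Bu3Sn)2 cat., hν, benzene, 80 °C) would give racemic diethyl 2-(iodomethyl)-3,3-dimethylcyclopentane-1,1-dicarboxylate F6.
- LiOH and then HCl would convert F6 into the racemic cis-fused lactone acid F7, the cis carboxylate displacing iodide.
- Crystallisation with 1-phenylethylamine, using the enantiomer that forms the less soluble salt with the wanted acid, would give the 1-phenylethylammonium salt of the (3aR,6aS) acid F8, and aqueous HCl would release 10.

Step 8. O-alkylation of the ambident enolates and an incomplete second alkylation at the increasingly hindered C5 may give mixtures of enol ethers and monoprenyl compound. The fallback sets out from 14 and returns at 17. Tsuji–Trost double C-allylation of 14 with allyl methyl carbonate and Pd(PPh3)4 in THF would give the gem-diallyl trione F9; O-allyl products re-ionise under zerovalent palladium and funnel to carbon. Cross-metathesis with 2-methylbut-2-ene under the second-generation Grubbs catalyst would then convert both allyl groups into prenyl groups and give 17.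

Further compounds
F1 | step 10 | spiro-bridged chloride: enol trione with C7–C10 bond formed, hydroxyl on C10, chlorine on C8 and one prenyl group on C5 | CC(C)=CC[C@@]12C[C@@H]([C@@H](O)[C@@H]3C(C)(C)CC[C@]3(C1=O)C(=O)C(C(=O)c1ccccc1)=C2O)C(C)(C)Cl
F2 | step 3 | 3,3-dimethylpent-4-en-1-ol | OCCC(C)(C)C=C
F3 | step 3 | 5-iodo-3,3-dimethylpent-1-ene | ICCC(C)(C)C=C
F4 | step 3 | diethyl 2-(3,3-dimethylpent-4-en-1-yl)propanedioate | CCOC(=O)C(CCC(C)(C)C=C)C(=O)OCC
F5 | step 3 | diethyl 2-iodo-2-(3,3-dimethylpent-4-en-1-yl)propanedioate | CCOC(=O)C(I)(CCC(C)(C)C=C)C(=O)OCC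
F6 | step 3 | diethyl 2-(iodomethyl)-3,3-dimethylcyclopentane-1,1-dicarboxylate (racemic) | CCOC(=O)C1(C(=O)OCC)CCC(C)(C)C1CI
F7 | step 3 | racemic cis-fused 4,4-dimethyl-1-oxohexahydro-1H-cyclopenta[c]furan-6a-carboxylic acid | OC(=O)[C@]12CCC(C)(C)[C@H]1COC2=O.OC(=O)[C@@]12CCC(C)(C)[C@@H]1COC2=O
F8 | step 3 | 1-phenylethylammonium (3aR,6aS)-4,4-dimethyl-1-oxohexahydro-1H-cyclopenta[c]furan-6a-carboxylate (the structure does not show the hand of the amine) | CC([NH3+])c1ccccc1.[O-]C(=O)[C@]12CCC(C)(C)[C@H]1COC2=O
F9 | step 8 | (1R,5S)-7-benzoyl-8-hydroxy-1-(hydroxymethyl)-2,2-dimethyl-9,9-di(prop-2-en-1-yl)spiro[4.5]dec-7-ene-6,10-dione | OC[C@@H]1C(C)(C)CC[C@]12C(=O)C(C(=O)c3ccccc3)=C(O)C(CC=C)(CC=C)C2=O
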